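## Structural features

The target (C28H24O6) is a 19-membered macrocyclic bis(bibenzyl) of four benzene rings joined in the order ring A–O–ring B–CH2CH2–ring C–O–ring D–CH2CH2–back to ring A. Rings A and C are 5-alkyl-3-aryloxybenzene-1,2-diols, ring B is a para-phenylene and ring D a meta-phenylene. The molecule has no stereocentre, so no stereocentres stand next to each other and every selectivity question is regiochemical or chemoselective. The fragile groups are the two free catechols, which oxidise in air to ortho-quinones and chelate metals; they are therefore kept as methyl ethers until the last step. The diaryl ethers and the ethano bridges are robust. The real difficulty lies in the two diaryl ether bonds, each ortho to an oxygen substituent on an electron-rich ring, and in closing the 19-membered ring. The key step exploits ring D: its ether oxygen (from ring C) and its bridge carbon (towards ring A) are 1,3-related, exactly as the C4 oxygen and the C6 methyl group of 4-hydroxy-6-methyl-2-pyrone (6). Carbons C3 to C6 of that pyrone can thus become four carbons of ring D, the other two coming from an ethyne surrogate.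

## Logic of the disconnections

18 to 17: the four O–CH3 bonds are cut. The catechols of 18 would not survive bases, heat or palladium, whereas the methoxy groups of 17 do and arrive already in place with 1. No protecting-group step is needed anywhere else. The forward step must cleave four aryl methyl ethers and spare two diaryl ethers, which a boron Lewis acid does because only the sp3 O–C bonds can be attacked by bromide.

17 to 15 (through 16): the bond between the ring B carbon para to the ether oxygen and the neighbouring CH2 of the bridge to ring C is cut. This opens the macrocycle to an open chain with an aryl bromide at one end and a vinyl group at the other. Both diaryl ethers, which are harder to make in a ring, are already present. The forward step needs terminal hydroboration to 16 and an intramolecular sp3–sp2 coupling that outruns oligomerisation and beta-hydride elimination.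

15 to 14: the vinyl C=C bond is cut back to the aldehyde. An alkene on ring C could not be carried through the cycloaddition, where it would compete as a dienophile and trap sulfenic acid; the aldehyde is inert there. The forward step is a methylenation of a non-enolisable aldehyde next to an aryl bromide.

14 to 10 and 11 (through 13 and 12): two ring D carbon–carbon bonds are cut, namely those that join the unsubstituted CH–CH edge to the bridge-bearing carbon and to the CH ortho to the ether oxygen. The meta pattern is then coded in a pyrone and no metal-mediated coupling of the hindered ring C phenol onto a meta-substituted arene is needed. Ring D disappears and 10 is reached from three simple pieces. The forward step demands that the donor-substituted pyrone adds 11 before it decomposes, and that nothing else in 10 can act as diene or dienophile.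

10 to 9 and 1: the bond between pyrone C4 and the ring C oxygen is cut. C4 of 9 is a vinylogous acyl halide carbon, so the ortho-methoxy phenol 1 can be attached by addition–elimination under mild base without a metal. Ring C then comes from the same commercial compound as ring A. The forward step needs attack at C4 and not at C2 or C6, and exclusion of water.

9 to 8: the C4–Br bond is cut back to C4–OH. The hydroxyl of the vinylogous acid is no leaving group; a bromide is chosen over a sulfonate because it offers a phenoxide only one electrophilic site. The forward step must exchange OH for Br without harming the aryl ethers.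

8 to 5 and 6 (through 7): the CH2–CH2 bond of the bridge between the benzylic carbon of ring A and the carbon on pyrone C6 is cut. The methyl carbon of 6 is the most basic site of its dianion 7 and is alkylated by benzylic halides. Compound 6 thereby supplies four ring D carbons and one bridge carbon. The forward step needs C-alkylation at the methyl carbon, not at oxygen or C3, and a base that leaves the ring B bromide alone.

5 to 4 to 3: the benzylic C–Br and C–H bonds are traced back to the aldehyde, which is the oxidation level of the commercial material and is inert during ether formation. The forward steps are routine reduction and bromination.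

3 to 1 and 2: the ring B carbon–oxygen bond of the A–O–B diaryl ether is cut. On monocyclic partners an oxidative copper coupling at room temperature tolerates aldehyde and bromide, and ring B arrives with its handle for the macrocyclisation. The forward step must O-arylate an ortho-methoxy phenol through the boron of 2 and leave its C–Br bond intact.

## Other disconnections considered

Alternative 1: The cut is the ring B carbon–oxygen bond of the A–O–B diaryl ether, traced back to the 20-membered aryl ester A2, in which the ring A phenol is acylated by a ring B benzoic acid.
- **Forward key step:** a zerovalent nickel catalyst with a chelating bis(dicyclohexylphosphino)thiophene ligand and a phosphate base would insert into the acyl C–O bond of A2, lose carbon monoxide and reductively eliminate the diaryl ether, contracting the ring to the tetra-O-methyl macrocycle A1. A1 is the same compound as 17.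
- **In its favour:** macrolactonisation of a phenol is one of the most dependable ring closures, the hardest ether is formed last with loss of only CO, and A1 is one deprotection from the target.
- **Against it here:** decarbonylative etherification is best established for electron-poor or azine carboxylates. A2 is a para-alkyl benzoate of an ortho-methoxy phenol, electron-rich on both sides, so oxidative addition and C–O reductive elimination should both be slow. The contraction from 20 to 19 members must also pay strain at high temperature, where ester exchange to oligomers can compete. The seco acid for A2 still needs the ring C–O–ring D ether and both bridges, so ring D is not addressed.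
- **Comparison:** on structure it solves an ether that the chosen plan makes in step 1 on simple partners. On mechanism it relies on a less certain elementary step than the pyrone cycloaddition. On step economy it is about equal or longer. Its ring closure by lactonisation is the better of the two macrocyclisations when set against step 9, and its final deprotection is equal.

Alternative 2: The cut removes two ring C carbon–carbon bonds, so that ring C is assembled from the squarate-derived 4-chloro-2,3-diisopropoxycyclobut-2-en-1-one A4 and the 2-stannylalkene A5, which carries ring B as a silyl ether.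
- **Forward key step:** palladium-catalysed Stille coupling joins A4 and A5; the resulting alkenylcyclobutenone opens in a four-electron electrocyclic step and recloses in a six-electron step, and tautomerisation gives the phenol A3.
- **In its favour:** the trioxygenated ring forms with unambiguous regiochemistry and one free hydroxyl exactly where the ether to ring D is needed. The isopropyl ethers fall to a milder Lewis acid than methyl ethers need, and the cascade runs at moderate temperature.
- **Against it here:** it builds a ring whose substitution pattern is bought in 1. A4 and A5 each need their own preparation, tin waste is unavoidable, and after A3 the ether to ring D, the ether to ring A, the second bridge and the macrocyclisation all remain.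
- **Comparison:** on structure it leaves the meta pattern of ring D and the ring closure untouched. On mechanism the coupling and electrocyclic cascade is arguably more predictable in rate than the cycloaddition of step 7, which is a point in its favour. On step economy it is clearly longer. The differentiated free phenol is equal to what 1 already offers, and the milder final deprotection is better.

Alternative 3: The cut removes two ring A carbon–carbon bonds, so that ring A is assembled from the diazo enone A7 and di-tert-butoxyethyne A8.
- **Forward key step:** irradiation of A7 triggers a Wolff rearrangement; ketene–alkyne (2+2) addition with A8, four-electron ring opening and six-electron closure give the phenol A6. A6 already carries ring D as a 3-bromophenyl group.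
- **In its favour:** the 1,2,3-trioxygenated pattern forms with full regiocontrol and a free hydroxyl for the ether to ring B. The tert-butyl ethers can be removed with acid, and the meta pattern of ring D is simply bought.
- **Against it here:** the pattern of ring A is commercial in 1. A7 needs several steps and diazo handling, A8 is a sensitive alkyne, the tert-butyl ethers may lose isobutene in the thermal stage, and irradiation next to an aryl bromide risks C–Br homolysis. After A6, the ring C–O–ring D ether must be made by a metal-catalysed coupling of a hindered ortho-methoxy phenol with that bromide, the very coupling the chosen plan avoids.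
- **Comparison:** on structure, buying ring D is equal to or simpler than building it from 6, but the cost is moved to the ether bond. On mechanism the pericyclic cascade is well understood, though photochemical scale-up is a drawback. On step economy it is longer. The acid-labile protecting groups give a milder endgame than step 10, which is better.

Key step: step 7

Remark on the chemistry: ring C is carried through the cycloaddition as an aldehyde, not an ester, because a non-enolisable aryl aldehyde is an equally inert spectator there and reaches the styrene in one step. The pyrone C4 oxygen is activated as the bromide, not as a sulfonate, because a phenoxide can attack the sulfur of an enol sulfonate.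

## Route

Step 1
Reactants: 1 3-hydroxy-4,5-dimethoxybenzaldehyde; 2 (4-bromophenyl)boronic acid
Product: 3 3-(4-bromophenoxy)-4,5-dimethoxybenzaldehyde
Conditions: 2 (2 equiv), Cu(OAc)2 (1 equiv), pyridine (5 equiv), 4 Å MS, CH2Cl2, dry air, rt
Reagents that add atoms: none
Why: Chan–Lam O-arylation: the aryl group is transferred from boron to a divalent copper phenoxide, air oxidation to trivalent copper is followed by C–O reductive elimination, and at room temperature neither the aldehyde nor the C–Br bond reacts.

Step 2
Reactants: 3 3-(4-bromophenoxy)-4,5-dimethoxybenzaldehyde
Product: 4 [3-(4-bromophenoxy)-4,5-dimethoxyphenyl]methanol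
Conditions: NaBH4, MeOH/THF, 0 °C
Reagents that add atoms: none
Why: Borohydride reduction of an aryl aldehyde to the benzylic alcohol; aryl bromide and ethers are inert to NaBH4.

Step 3
Reactants: 4 [3-(4-bromophenoxy)-4,5-dimethoxyphenyl]methanol
Product: 5 1-(4-bromophenoxy)-5-(bromomethyl)-2,3-dimethoxybenzene
Conditions: PBr3, CH2Cl2, 0 °C
Reagents that add atoms: phosphorus tribromide, BrP(Br)Br
Why: Conversion of a benzylic alcohol into the bromide through its phosphite ester and SN2 attack of bromide; the electron-rich benzylic position reacts fast at 0 °C.

Step 4
Reactants: 6 4-hydroxy-6-methyl-2H-pyran-2-one; 5 1-(4-bromophenoxy)-5-(bromomethyl)-2,3-dimethoxybenzene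
Product: 8 6-{2-[3-(4-bromophenoxy)-4,5-dimethoxyphenyl]ethyl}-4-hydroxy-2H-pyran-2-one, via dilithium pyrone dianion 7 (not isolated)
Conditions: 6 (1.5 equiv), LiN(iPr)2 (3.1 equiv), THF/DMPU, −78 °C; then 5, −78 to −20 °C; aq. HCl
Reagents that add atoms: none
Why: Dianion alkylation: after the 4-OH, the C6 methyl group is deprotonated as a vinylogous position, and the dianion 7 reacts at this most basic carbon with the benzylic bromide by SN2; an amide base is used in place of an alkyllithium so that the ring B bromide undergoes no halogen–metal exchange.

Step 5
Reactants: 8 6-{2-[3-(4-bromophenoxy)-4,5-dimethoxyphenyl]ethyl}-4-hydroxy-2H-pyran-2-one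
Product: 9 4-bromo-6-{2-[3-(4-bromophenoxy)-4,5-dimethoxyphenyl]ethyl}-2H-pyran-2-one
Conditions: Bu4NBr (1.2 equiv), P2O5 (2.5 equiv), toluene, 100 °C
Reagents that add atoms: tetrabutylammonium bromide, CCCC[N+](CCCC)(CCCC)CCCC.[Br-]
Why: Dehydroxy-bromination of a vinylogous acid: O-phosphorylation turns the C4 oxygen into a leaving group and bromide replaces it by addition–elimination, as is known for 4-hydroxy-6-alkyl-2-pyrones; aryl ethers and the aryl bromide are untouched.

Step 6
Reactants: 9 4-bromo-6-{2-[3-(4-bromophenoxy)-4,5-dimethoxyphenyl]ethyl}-2H-pyran-2-one; 1 3-hydroxy-4,5-dimethoxybenzaldehyde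
Product: 10 3-[(6-{2-[3-(4-bromophenoxy)-4,5-dimethoxyphenyl]ethyl}-2-oxo-2H-pyran-4-yl)oxy]-4,5-dimethoxybenzaldehyde
Conditions: 1 (1.1 equiv), K2CO3, dry MeCN, rt to 50 °C
Reagents that add atoms: none
Why: Addition–elimination at a vinylogous acyl bromide: the phenoxide adds to C4 and bromide leaves, the same reaction type by which 4-halocoumarins and 4-halopyrones give 4-aryloxy derivatives; addition at C6 or C2 is reversible, and the mild carbonate base leaves the aldehyde alone.

Step 7
Reactants: 10 3-[(6-{2-[3-(4-bromophenoxy)-4,5-dimethoxyphenyl]ethyl}-2-oxo-2H-pyran-4-yl)oxy]-4,5-dimethoxybenzaldehyde; 11 phenyl vinyl sulfoxide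
Product: 14 3-(3-{2-[3-(4-bromophenoxy)-4,5-dimethoxyphenyl]ethyl}phenoxy)-4,5-dimethoxybenzaldehyde, via bicyclic lactone adduct 12 (not isolated), via sulfinylcyclohexadiene 13 (not isolated)
Conditions: 11 (6 equiv), CaCO3, 1,2-dichlorobenzene, 150 °C, Ar
Reagents that add atoms: none
Why: The C3=C4–C5=C6 unit of the pyrone in 10 adds the alkene of 11 across C3 and C6 in a thermal (4+2) cycloaddition to give the 2-oxabicyclo[2.2.2]octenone 12, whose lactone bridge leaves as carbon dioxide by cycloreversion to the 5-sulfinylcyclohexa-1,3-diene 13. Thermal syn-elimination of benzenesulfenic acid through a five-membered transition state then aromatises 13, so that 11 serves as an ethyne equivalent. The closest known reaction type is the Diels–Alder reaction of 2-pyrones with alkynes or alkyne surrogates with loss of carbon dioxide, together with the established use of aryl vinyl sulfoxides as ethyne equivalents. Ring D is closed by intermolecular (4+2) annulation: four of its carbons are pyrone C3 to C6, two come from 11, and the new bonds are those from old C3 and old C6 to the two carbons of 11. The stereocentres of 12 and 13 (bridgeheads, the sulfinyl-bearing carbon and sulfur) form without control and all vanish on aromatisation, so neither facial nor endo/exo selectivity is needed, and both orientations of 11 converge on 14 because sulfur is lost. What is needed is chemoselectivity: 10 contains no other diene or dienophile, its aryl bromide, aldehyde and methyl ethers are thermally inert, and the excess of 11 lets the bimolecular addition outrun decomposition. The 4-aryloxy donor raises the diene HOMO, with its largest coefficient at C3, so the pairing with the acceptor alkene is of normal electron demand. CaCO3 buffers the sulfenic acid, which otherwise self-condenses, and so protects the vinylogous aryl ester of 10.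

Step 8
Reactants: 14 3-(3-{2-[3-(4-bromophenoxy)-4,5-dimethoxyphenyl]ethyl}phenoxy)-4,5-dimethoxybenzaldehyde
Product: 15 1-(4-bromophenoxy)-5-{2-[3-(5-ethenyl-2,3-dimethoxyphenoxy)phenyl]ethyl}-2,3-dimethoxybenzene
Conditions: Ph3PCH3Br, KOtBu, THF, 0 °C to rt
Reagents that add atoms: methyltriphenylphosphonium bromide, C[P+](c1ccccc1)(c1ccccc1)c1ccccc1.[Br-]
Why: Wittig methylenation of a non-enolisable aryl aldehyde; the alkoxide-generated ylide does not touch the aryl bromide or the ethers.

Step 9
Reactants: 15 1-(4-bromophenoxy)-5-{2-[3-(5-ethenyl-2,3-dimethoxyphenoxy)phenyl]ethyl}-2,3-dimethoxybenzene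
Product: 17 tetra-O-methyl macrocycle (target with all four OH as OMe), via B-alkyl-9-BBN borane 16 (not isolated)
Conditions: 9-BBN (1.5 equiv), THF, rt; then H2O and slow addition (syringe pump) to Pd(dppf)Cl2 (10 mol %), Cs2CO3 (3 equiv), DMF/THF/H2O, 70 °C, final concentration about 2 mM
Reagents that add atoms: none
Why: Anti-Markovnikov hydroboration of the styrene by 9-BBN puts boron on the terminal carbon, and an intramolecular B-alkyl Suzuki–Miyaura coupling closes the ring: zerovalent palladium inserts into the ring B C–Br bond, the hydroxyborate transfers its primary alkyl group and reductive elimination forms the sp3–sp2 bond. The wide-bite-angle dppf ligand disfavours beta-hydride elimination, and slow addition at high dilution favours the 19-membered ring over oligomers.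

Step 10
Reactants: 17 tetra-O-methyl macrocycle
Product: 18 target tetraphenol CNP0511668.0
Conditions: BBr3 (10 equiv), CH2Cl2, −78 °C to rt; then ice-water, work-up under argon
Reagents that add atoms: none
Why: Lewis-acid demethylation: BBr3 coordinates each methoxy oxygen and bromide attacks the methyl carbon by SN2, whereas the diaryl ethers have only sp2 C–O bonds and are not cleaved; hydrolysis of the aryl borates frees the two catechols, and there is no stereocentre to protect.

## Compound list

1 | 3-hydroxy-4,5-dimethoxybenzaldehyde | COc1cc(C=O)cc(O)c1OC | starting material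
2 | (4-bromophenyl)boronic acid | OB(O)c1ccc(Br)cc1 | starting material
3 | 3-(4-bromophenoxy)-4,5-dimethoxybenzaldehyde | COc1cc(C=O)cc(Oc2ccc(Br)cc2)c1OC | intermediate
4 | [3-(4-bromophenoxy)-4,5-dimethoxyphenyl]methanol | COc1cc(CO)cc(Oc2ccc(Br)cc2)c1OC | intermediate
5 | 1-(4-bromophenoxy)-5-(bromomethyl)-2,3-dimethoxybenzene | COc1cc(CBr)cc(Oc2ccc(Br)cc2)c1OC | intermediate
6 | 4-hydroxy-6-methyl-2H-pyran-2-one | Cc1cc(O)cc(=O)o1 | starting material
7 | dilithium dianion of 6 (4-oxide and 6-methylide; not isolated) | [Li+].[Li+].[CH2-]C1=CC([O-])=CC(=O)O1 | intermediate
8 | 6-{2-[3-(4-bromophenoxy)-4,5-dimethoxyphenyl]ethyl}-4-hydroxy-2H-pyran-2-one | O=c1cc(O)cc(CCc2cc(OC)c(OC)c(Oc3ccc(Br)cc3)c2)o1 | intermediate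
9 | 4-bromo-6-{2-[3-(4-bromophenoxy)-4,5-dimethoxyphenyl]ethyl}-2H-pyran-2-one | O=c1cc(Br)cc(CCc2cc(OC)c(OC)c(Oc3ccc(Br)cc3)c2)o1 | intermediate
10 | 3-[(6-{2-[3-(4-bromophenoxy)-4,5-dimethoxyphenyl]ethyl}-2-oxo-2H-pyran-4-yl)oxy]-4,5-dimethoxybenzaldehyde | O=c1cc(Oc2cc(C=O)cc(OC)c2OC)cc(CCc2cc(OC)c(OC)c(Oc3ccc(Br)cc3)c2)o1 | intermediate
11 | phenyl vinyl sulfoxide (racemic at sulfur) | C=CS(=O)c1ccccc1 | starting material
12 | 3-({1-{2-[3-(4-bromophenoxy)-4,5-dimethoxyphenyl]ethyl}-3-oxo-7-(phenylsulfinyl)-2-oxabicyclo[2.2.2]oct-5-en-5-yl}oxy)-4,5-dimethoxybenzaldehyde (mixture of stereoisomers; the regioisomer with sulfur at C8 converges likewise; not isolated) | O=C1OC2(CCc3cc(OC)c(OC)c(Oc4ccc(Br)cc4)c3)C=C(Oc3cc(C=O)cc(OC)c3OC)C1CC2S(=O)c1ccccc1 | intermediate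
13 | 3-({3-{2-[3-(4-bromophenoxy)-4,5-dimethoxyphenyl]ethyl}-4-(phenylsulfinyl)cyclohexa-1,3-dien-1-yl... 5-sulfinylcyclohexa-1,3-diene formed from 12 by loss of CO2}oxy)-4,5-dimethoxybenzaldehyde (mixture of stereoisomers; not isolated) | O=S(c1ccccc1)C1CC=C(Oc2cc(C=O)cc(OC)c2OC)C=C1CCc1cc(OC)c(OC)c(Oc2ccc(Br)cc2)c1 | intermediate
14 | 3-(3-{2-[3-(4-bromophenoxy)-4,5-dimethoxyphenyl]ethyl}phenoxy)-4,5-dimethoxybenzaldehyde | O=Cc1cc(OC)c(OC)c(Oc2cccc(CCc3cc(OC)c(OC)c(Oc4ccc(Br)cc4)c3)c2)c1 | intermediate
15 | 1-(4-bromophenoxy)-5-{2-[3-(5-ethenyl-2,3-dimethoxyphenoxy)phenyl]ethyl}-2,3-dimethoxybenzene | C=Cc1cc(OC)c(OC)c(Oc2cccc(CCc3cc(OC)c(OC)c(Oc4ccc(Br)cc4)c3)c2)c1 | intermediate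
16 | 9-{2-[3-(3-{2-[3-(4-bromophenoxy)-4,5-dimethoxyphenyl]ethyl}phenoxy)-4,5-dimethoxyphenyl]ethyl}-9-borabicyclo[3.3.1]nonane (not isolated) | COc1cc(CCB2C3CCCC2CCC3)cc(Oc2cccc(CCc3cc(OC)c(OC)c(Oc4ccc(Br)cc4)c3)c2)c1OC | intermediate
17 | tetra-O-methyl macrocycle: the 19-membered ring A–O–B–CH2CH2–C–O–D–CH2CH2 with the four hydroxyls of the target as methoxy groups | COc1cc2cc(c1OC)Oc1ccc(cc1)CCc1cc(OC)c(OC)c(c1)Oc1cccc(c1)CC2 | intermediate
18 | CNP0511668.0, the macrocyclic bis(bibenzyl) tetraphenol (no stereocentre) | Oc1cc2cc(c1O)Oc1ccc(cc1)CCc1cc(O)c(O)c(c1)Oc1cccc(c1)CC2 | target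

## Step count and least certain steps

Total step count: 10. Longest linear sequence: 10 steps (1 → 3 → 4 → 5 → 8 → 9 → 10 → 14 → 15 → 17 → 18); 2, 6 and 11 are bought.

**Step 7 (key step).**
- What may go wrong: the cycloaddition of the donor-substituted pyrone may be slower than polymerisation or thermal breakdown of the dienophile. Water from self-condensation of the sulfenic acid may cleave the vinylogous aryl ester of 10. Double-bond migration in 13 could also open a path in which the ring C phenol is lost instead of sulfenic acid.
- Fallback, from 5 back to 14, with ring D taken from a purchased meta-disubstituted benzene: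
  - 5 with PPh3 (toluene, reflux) should give {[3-(4-bromophenoxy)-4,5-dimethoxyphenyl]methyl}triphenylphosphonium bromide F1.
  - Wittig reaction with commercial 3-iodobenzaldehyde (KOtBu, THF, 0 °C) should give 1-(4-bromophenoxy)-5-[2-(3-iodophenyl)ethenyl]-2,3-dimethoxybenzene F2 as an E/Z mixture.
  - Diimide reduction (p-toluenesulfonyl hydrazide, NaOAc, THF/H2O, reflux), which spares both carbon–halogen bonds, should give 1-(4-bromophenoxy)-5-[2-(3-iodophenyl)ethyl]-2,3-dimethoxybenzene F3.
  - Ullmann coupling of F3 with 1 (CuI, N,N-dimethylglycine, Cs2CO3, dioxane, 90 °C), where the iodide should react ahead of the electron-rich ring B bromide, should give 14.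

**Step 9.**
- What may go wrong: intermolecular coupling to dimers and oligomers; loss of the alkylborane by protodeboronation or beta-hydride elimination during the long slow addition; hydrodebromination of ring B.
- Fallback, from 15 back to 17, avoiding the fragile borane: an intramolecular Mizoroki–Heck reaction (Pd(OAc)2, P(o-tol)3, Et3N, DMF, 100 °C, high dilution) should give the macrocyclic (E)-stilbene F4. Hydrogenation (H2, Pd/C, that is palladium on carbon, EtOAc, rt) should then give 17.

**Step 4.**
- What may go wrong: poor solubility of the dianion, competing O-alkylation or a second alkylation, and base-induced self-coupling of the benzylic bromide.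
- Fallback, from 5 back to 8, building the pyrone after the alkylation:
  - The dianion of pentane-2,4-dione (LiN(iPr)2, 2 equiv, THF, 0 °C) is alkylated by 5 at its terminal carbon to give 6-[3-(4-bromophenoxy)-4,5-dimethoxyphenyl]hexane-2,4-dione F5.
  - A second dianion, formed at the methyl terminus, is carboxylated (CO2, THF, −78 °C) to 7-[3-(4-bromophenoxy)-4,5-dimethoxyphenyl]-3,5-dioxoheptanoic acid F6.
  - Cyclodehydration (1,1'-carbonyldiimidazole, THF, rt) should give 8.

**Step 1.**
- What may go wrong: sluggish O-arylation of the ortho-methoxy phenol, with the boronic acid consumed by homocoupling and oxidation to the phenol.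
- Fallback, from 1 back to 3: Ullmann coupling of 1 with commercial 1-bromo-4-iodobenzene (CuI, N,N-dimethylglycine, Cs2CO3, dioxane, 90 °C), in which the iodide reacts selectively. This fallback makes no compound outside the list (F0).

## Further compounds

F1 | step 7 | {[3-(4-bromophenoxy)-4,5-dimethoxyphenyl]methyl}triphenylphosphonium bromide | COc1cc(C[P+](c2ccccc2)(c2ccccc2)c2ccccc2)cc(Oc2ccc(Br)cc2)c1OC.[Br-]
F2 | step 7 | 1-(4-bromophenoxy)-5-[2-(3-iodophenyl)ethenyl]-2,3-dimethoxybenzene (E/Z mixture) | COc1cc(C=Cc2cccc(I)c2)cc(Oc2ccc(Br)cc2)c1OC
F3 | step 7 | 1-(4-bromophenoxy)-5-[2-(3-iodophenyl)ethyl]-2,3-dimethoxybenzene | COc1cc(CCc2cccc(I)c2)cc(Oc2ccc(Br)cc2)c1OC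
F4 | step 9 | macrocyclic (E)-stilbene: 17 with a trans CH=CH in place of the ring B to ring C CH2CH2 bridge | COc1cc2cc(c1OC)Oc1ccc(cc1)/C=C/c1cc(OC)c(OC)c(c1)Oc1cccc(c1)CC2
F5 | step 4 | 6-[3-(4-bromophenoxy)-4,5-dimethoxyphenyl]hexane-2,4-dione | CC(=O)CC(=O)CCc1cc(OC)c(OC)c(Oc2ccc(Br)cc2)c1
F6 | step 4 | 7-[3-(4-bromophenoxy)-4,5-dimethoxyphenyl]-3,5-dioxoheptanoic acid | OC(=O)CC(=O)CC(=O)CCc1cc(OC)c(OC)c(Oc2ccc(Br)cc2)c1
F0 | step 1 | none | none
A1 | alternative 1 | tetra-O-methyl macrocycle (identical with 17) | COc1cc2cc(c1OC)Oc1ccc(cc1)CCc1cc(OC)c(OC)c(c1)Oc1cccc(c1)CC2
A2 | alternative 1 | 20-membered aryl ester: ring A phenol acylated by the ring B benzoic acid, otherwise as A1 | COc1cc2cc(c1OC)OC(=O)c1ccc(cc1)CCc1cc(OC)c(OC)c(c1)Oc1cccc(c1)CC2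
A3 | alternative 2 | 2,3-diisopropoxy-5-{2-[4-(triisopropylsilyloxy)phenyl]ethyl}phenol | CC(C)Oc1cc(CCc2ccc(O[Si](C(C)C)(C(C)C)C(C)C)cc2)cc(O)c1OC(C)C
A4 | alternative 2 | 4-chloro-2,3-diisopropoxycyclobut-2-en-1-one (racemic) | CC(C)OC1=C(OC(C)C)C(Cl)C1=O
A5 | alternative 2 | tributyl{4-[4-(triisopropylsilyloxy)phenyl]but-1-en-2-yl}stannane | CCCC[Sn](CCCC)(CCCC)C(=C)CCc1ccc(O[Si](C(C)C)(C(C)C)C(C)C)cc1
A6 | alternative 3 | 5-[2-(3-bromophenyl)ethyl]-2,3-di-tert-butoxyphenol | CC(C)(C)Oc1cc(CCc2cccc(Br)c2)cc(O)c1OC(C)(C)C
A7 | alternative 3 | 5-(3-bromophenyl)-1-diazo-3-methylidenepentan-2-one | C=C(CCc1cccc(Br)c1)C(=O)C=[N+]=[N-]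
A8 | alternative 3 | di-tert-butoxyethyne | CC(C)(C)OC#COC(C)(C)C
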